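Assumption: the target is read as all‑E (4S,5S,6S,5'S,6'S)‑4‑hydroxy‑5,6,5',6'‑tetrahydro‑β,β‑caroten‑4'‑one; carotenoid numbering (ring C1–C6, chain C7–C15, primes for the keto half) is used in the comments.

**Retrosynthetic overview**
- C40 = C15 phosphonium salt (hydroxy end, ring A) + C10 trienedial + C15 phosphonium salt (keto end as dioxolane, ring B), joined by two Wittig reactions at C11=C12 and C11'=C12'; the ketal is removed last.
- Both C15 salts come from one C15 dienoate (Horner–Wadsworth–Emmons of a ring aldehyde with a C5 phosphonate); the 4‑OH of ring A is set by a ketoreductase on the C15 keto ester.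
- The ring aldehyde comes from a trans‑2,4,4‑trimethyl‑3‑(oxymethyl)cyclohexanone, made from (R)‑α‑cyclogeraniol by hydroboration, oxidation and C5 equilibration.
- C6 of α‑cyclogeraniol is set by a [2,3]‑Wittig–Still shift from (S)‑2,4,4‑trimethylcyclohex‑2‑enol, itself made by CBS reduction (first stereocentre).
- Ring order: the one carbocycle is built first (Robinson annulation) and serves both end groups; the only other ring is the temporary dioxolane.

**Step 1**
Reactants: 1 isobutyraldehyde (2-methylpropanal); 2 ethyl vinyl ketone (pent-1-en-3-one)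
Product: 4 2,4,4-trimethylcyclohex-2-en-1-one, via 2,2-dimethyl-5-oxoheptanal 3 (not isolated)
Conditions: H2SO4 (cat.), neat, 45–50 °C; then benzene, reflux, Dean–Stark
Reagents that add atoms: none
Why: Acid-catalysed Robinson annulation, in which the enol of 1 adds to enone 2 (Michael) and the keto aldehyde closes by intramolecular aldol condensation; no stereocentre is formed.

**Step 2**
Reactants: 4 2,4,4-trimethylcyclohex-2-en-1-one
Product: 5 (1S)-2,4,4-trimethylcyclohex-2-en-1-ol
Conditions: (R)-Me-CBS oxazaborolidine [(3aR)-1-methyl-3,3-diphenyltetrahydro-1H,3H-pyrrolo[1,2-c][1,3,2]oxazaborole] (10 mol %), BH3·SMe2, THF, −20 °C; MeOH, then aqueous work-up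
Reagents that add atoms: none
Why: Corey–Bakshi–Shibata reduction, in which the catalyst–borane complex binds the carbonyl away from the larger trisubstituted-alkene arm and delivers hydride 1,2 to one face, setting the first stereocentre (1S) by asymmetric catalysis.

**Step 3**
Reactants: 5 (1S)-2,4,4-trimethylcyclohex-2-en-1-ol
Product: 6 tributyl({[(1S)-2,4,4-trimethylcyclohex-2-en-1-yl]oxy}methyl)stannane
Conditions: KH, THF, 0 °C; then Bu3SnCH2I, rt
Reagents that add atoms: tributyl(iodomethyl)stannane, CCCC[Sn](CCCC)(CCCC)CI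
Why: Williamson etherification of the potassium alkoxide with the primary iodide; the carbinol centre is not touched.

**Step 4**
Reactants: 6 tributyl({[(1S)-2,4,4-trimethylcyclohex-2-en-1-yl]oxy}methyl)stannane
Product: 8 [(1R)-2,6,6-trimethylcyclohex-2-en-1-yl]methanol ((R)-α-cyclogeraniol), via lithiomethyl ether 7 (not isolated)
Conditions: n-BuLi, THF, −78 °C to −20 °C; then H2O
Reagents that add atoms: none
Why: [2,3]-Wittig–Still rearrangement, in which tin–lithium exchange gives the α-alkoxymethyllithium that shifts suprafacially through a five-membered transition state, so the CH2O carbon arrives on the face that carried the oxygen and the 1S carbinol centre is traded for the ring stereocentre that becomes C6 of both end groups.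

**Step 5**
Reactants: 8 [(1R)-2,6,6-trimethylcyclohex-2-en-1-yl]methanol
Product: 9 benzyl [(1R)-2,6,6-trimethylcyclohex-2-en-1-yl]methyl ether
Conditions: NaH, BnBr, n-Bu4NI (cat.), THF/DMF, 0 °C to rt
Reagents that add atoms: benzyl bromide, BrCc1ccccc1
Why: Williamson benzylation gives a protecting group that survives borane, oxidation, base and acid and is later removed by hydrogenolysis once no alkene is present.

**Step 6**
Reactants: 9 benzyl [(1R)-2,6,6-trimethylcyclohex-2-en-1-yl]methyl ether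
Product: 11 (1R,2R,3S)-3-[(benzyloxy)methyl]-2,4,4-trimethylcyclohexan-1-ol (expected major isomer), via alkylborane 10 (not isolated)
Conditions: BH3·THF, THF, 0 °C to rt; then NaOH, H2O2, H2O, 0 °C to 40 °C
Reagents that add atoms: hydrogen peroxide, OO
Why: Hydroboration–oxidation places boron on the less substituted alkene carbon (C4) syn to the new C5–H, expected mainly on the face away from the CH2OBn group, and C–B oxidation goes with retention; the face chosen does not matter because C4 is oxidised in step 7 and C5 is equilibrated in step 8.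

**Step 7**
Reactants: 11 (1R,2R,3S)-3-[(benzyloxy)methyl]-2,4,4-trimethylcyclohexan-1-ol
Product: 12 (2R,3S)-3-[(benzyloxy)methyl]-2,4,4-trimethylcyclohexan-1-one (cis, with any trans epimer present)
Conditions: Dess–Martin periodinane, CH2Cl2, rt
Reagents that add atoms: none
Why: Dess–Martin oxidation of the secondary alcohol to the ring ketone (C4) leaves the benzyl ether untouched.

**Step 8**
Reactants: 12 (2R,3S)-3-[(benzyloxy)methyl]-2,4,4-trimethylcyclohexan-1-one
Product: 13 (2S,3S)-3-[(benzyloxy)methyl]-2,4,4-trimethylcyclohexan-1-one (trans)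
Conditions: K2CO3, MeOH, rt; chromatography, minor cis epimer recycled
Reagents that add atoms: none
Why: Base-mediated epimerisation through the enolate moves the α-methyl centre (C5) to the thermodynamically preferred trans isomer, the only one with both ring substituents equatorial, while C6 cannot enolise at this stage.

**Step 9**
Reactants: 13 (2S,3S)-3-[(benzyloxy)methyl]-2,4,4-trimethylcyclohexan-1-one
Product: 14 (6S,7S)-7-[(benzyloxy)methyl]-6,8,8-trimethyl-1,4-dioxaspiro[4.5]decane
Conditions: ethylene glycol, p-TsOH (cat.), benzene, reflux, Dean–Stark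
Reagents that add atoms: ethane-1,2-diol, OCCO
Why: Acid-catalysed ketalisation masks the ketone and locks C5 before C6 becomes α to an aldehyde, so the two centres are never enolisable at the same time.

**Step 10**
Reactants: 14 (6S,7S)-7-[(benzyloxy)methyl]-6,8,8-trimethyl-1,4-dioxaspiro[4.5]decane
Product: 15 [(6S,7S)-6,8,8-trimethyl-1,4-dioxaspiro[4.5]decan-7-yl]methanol
Conditions: H2 (1 atm), Pd/C (10%), EtOAc, rt
Reagents that add atoms: none
Why: Neutral hydrogenolysis of the benzyl ether leaves the dioxolane and both stereocentres unchanged.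

**Step 11**
Reactants: 15 [(6S,7S)-6,8,8-trimethyl-1,4-dioxaspiro[4.5]decan-7-yl]methanol
Product: 16 (6S,7S)-6,8,8-trimethyl-1,4-dioxaspiro[4.5]decane-7-carbaldehyde
Conditions: n-Pr4N[RuO4] (5 mol %), N-methylmorpholine N-oxide, 4 Å molecular sieves, CH2Cl2, rt
Reagents that add atoms: none
Why: Ley–Griffith oxidation stops at the aldehyde under near-neutral conditions, and the equatorial (trans) aldehyde is also the thermodynamic epimer at C6.

**Step 12**
Reactants: 16 (6S,7S)-6,8,8-trimethyl-1,4-dioxaspiro[4.5]decane-7-carbaldehyde; 17 ethyl (2E)-4-(diethoxyphosphoryl)-3-methylbut-2-enoate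
Product: 19 ethyl (2E,4E)-3-methyl-5-[(6S,7S)-6,8,8-trimethyl-1,4-dioxaspiro[4.5]decan-7-yl]penta-2,4-dienoate, via lithiated phosphonate 18 (not isolated)
Conditions: LiN(SiMe3)2, THF/DMPU, −78 °C; then 16, −78 °C to rt; chromatography (minor 2Z isomer removed)
Reagents that add atoms: none
Why: Horner–Wadsworth–Emmons olefination with the vinylogous phosphonate anion forms the C7=C8 bond E through the equilibrating adducts and brings in C8–C11 in one step.

**Step 13**
Reactants: 19 ethyl (2E,4E)-3-methyl-5-[(6S,7S)-6,8,8-trimethyl-1,4-dioxaspiro[4.5]decan-7-yl]penta-2,4-dienoate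
Product: 20 (2E,4E)-3-methyl-5-[(6S,7S)-6,8,8-trimethyl-1,4-dioxaspiro[4.5]decan-7-yl]penta-2,4-dien-1-ol
Conditions: i-Bu2AlH (2.5 equiv), CH2Cl2, −78 °C; aqueous potassium sodium tartrate
Reagents that add atoms: none
Why: Hydride reduction of the dienoate gives the allylic alcohol 1,2-selectively, and the tartrate work-up stays neutral for the ketal.

**Step 14**
Reactants: 20 (2E,4E)-3-methyl-5-[(6S,7S)-6,8,8-trimethyl-1,4-dioxaspiro[4.5]decan-7-yl]penta-2,4-dien-1-ol
Product: 21 (6S,7S)-7-[(1E,3E)-5-bromo-3-methylpenta-1,3-dien-1-yl]-6,8,8-trimethyl-1,4-dioxaspiro[4.5]decane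
Conditions: CBr4, PPh3, CH2Cl2, −20 °C to 0 °C; filtered through neutral alumina and used at once
Reagents that add atoms: carbon tetrabromide, BrC(Br)(Br)Br
Why: Appel bromination turns the primary allylic alcohol into the bromide without free acid, so the dioxolane survives.

**Step 15**
Reactants: 21 (6S,7S)-7-[(1E,3E)-5-bromo-3-methylpenta-1,3-dien-1-yl]-6,8,8-trimethyl-1,4-dioxaspiro[4.5]decane
Product: 22 triphenyl{(2E,4E)-3-methyl-5-[(6S,7S)-6,8,8-trimethyl-1,4-dioxaspiro[4.5]decan-7-yl]penta-2,4-dien-1-yl}phosphonium bromide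
Conditions: PPh3, EtOAc, rt, dark
Reagents that add atoms: triphenylphosphine, c1ccccc1P(c1ccccc1)c1ccccc1
Why: SN2 quaternisation at the primary allylic carbon gives the conjugated C15 phosphonium salt, which precipitates and can be recrystallised.

**Step 16**
Reactants: 19 ethyl (2E,4E)-3-methyl-5-[(6S,7S)-6,8,8-trimethyl-1,4-dioxaspiro[4.5]decan-7-yl]penta-2,4-dienoate
Product: 23 ethyl (2E,4E)-3-methyl-5-[(1S,6S)-2,2,6-trimethyl-5-oxocyclohexyl]penta-2,4-dienoate
Conditions: pyridinium p-toluenesulfonate, acetone/H2O (10:1), 50 °C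
Reagents that add atoms: water, O
Why: Mild acid hydrolysis of the dioxolane frees the ring ketone for the enzymatic step without touching the dienoate, and the trans C5 methyl is the thermodynamic epimer.

**Step 17**
Reactants: 23 ethyl (2E,4E)-3-methyl-5-[(1S,6S)-2,2,6-trimethyl-5-oxocyclohexyl]penta-2,4-dienoate
Product: 24 ethyl (2E,4E)-5-[(1S,5S,6S)-5-hydroxy-2,2,6-trimethylcyclohexyl]-3-methylpenta-2,4-dienoate
Conditions: ketoreductase (NADPH-dependent alcohol dehydrogenase, Prelog-selective, picked from a commercial panel), NADP+ (cat.), i-PrOH (10% v/v), potassium phosphate buffer pH 7.0, DMSO (5% v/v), 30 °C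
Reagents that add atoms: none
Why: Enzymatic asymmetric ketone reduction by a ketoreductase delivers the NADPH hydride to one carbonyl face under catalyst control to give the 4S carbinol (equatorial OH), which matches the substrate's own preference for axial attack, and the neutral buffer leaves the ester and C5 alone.

**Step 18**
Reactants: 24 ethyl (2E,4E)-5-[(1S,5S,6S)-5-hydroxy-2,2,6-trimethylcyclohexyl]-3-methylpenta-2,4-dienoate
Product: 25 (1S,2S,3S)-3-[(1E,3E)-5-hydroxy-3-methylpenta-1,3-dien-1-yl]-2,4,4-trimethylcyclohexan-1-ol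
Conditions: i-Bu2AlH (3.5 equiv), CH2Cl2, −78 °C to −40 °C; aqueous potassium sodium tartrate
Reagents that add atoms: none
Why: Hydride reduction of the ester to the allylic alcohol, with the free ring hydroxyl simply consuming one equivalent of hydride.

**Step 19**
Reactants: 25 (1S,2S,3S)-3-[(1E,3E)-5-hydroxy-3-methylpenta-1,3-dien-1-yl]-2,4,4-trimethylcyclohexan-1-ol
Product: 26 {(2E,4E)-5-[(1S,5S,6S)-5-hydroxy-2,2,6-trimethylcyclohexyl]-3-methylpenta-2,4-dien-1-yl}triphenylphosphonium bromide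
Conditions: PPh3·HBr, MeOH, rt, dark
Reagents that add atoms: triphenylphosphine hydrobromide, [Br-].c1ccccc1[PH+](c1ccccc1)c1ccccc1
Why: SN1-type substitution, in which the allylic alcohol ionises to a delocalised pentadienyl cation that PPh3 captures at the primary terminus, while the non-allylic ring hydroxyl does not ionise.

**Step 20**
Reactants: 22 triphenyl{(2E,4E)-3-methyl-5-[(6S,7S)-6,8,8-trimethyl-1,4-dioxaspiro[4.5]decan-7-yl]penta-2,4-dien-1-yl}phosphonium bromide; 27 (2E,4E,6E)-2,7-dimethylocta-2,4,6-trienedial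
Product: 29 (2E,4E,6E,8E,10E,12E)-2,7,11-trimethyl-13-[(6S,7S)-6,8,8-trimethyl-1,4-dioxaspiro[4.5]decan-7-yl]trideca-2,4,6,8,10,12-hexaenal, via ylide 28 (not isolated)
Conditions: 27 (2 equiv), 1,2-epoxybutane, EtOH, reflux; then n-heptane, reflux (Z to E); chromatography, excess 27 recovered
Reagents that add atoms: none
Why: Wittig olefination under neutral epoxide conditions, in which bromide opens the epoxide, the alkoxide forms the ylide, and the excess of dialdehyde limits reaction to one aldehyde; heating converts the hindered 11Z isomer to all-E.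

**Step 21**
Reactants: 26 {(2E,4E)-5-[(1S,5S,6S)-5-hydroxy-2,2,6-trimethylcyclohexyl]-3-methylpenta-2,4-dien-1-yl}triphenylphosphonium bromide; 29 (2E,4E,6E,8E,10E,12E)-2,7,11-trimethyl-13-[(6S,7S)-6,8,8-trimethyl-1,4-dioxaspiro[4.5]decan-7-yl]trideca-2,4,6,8,10,12-hexaenal
Product: 31 all-E (4S,5S,6S,5'S,6'S)-4',4'-(ethylenedioxy)-5,6,5',6'-tetrahydro-β,β-caroten-4-ol, via ylide 30 (not isolated)
Conditions: 26 (1.3 equiv), 1,2-epoxybutane, EtOH, reflux, dark, Ar; then n-heptane, reflux (Z to E); crystallisation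
Reagents that add atoms: none
Why: A second Wittig olefination under the same neutral conditions joins the hydroxy C15 unit to the C25 aldehyde at C11=C12, tolerating the free hydroxyl and the ketal, and thermal isomerisation gives the all-E C40 chain.

**Step 22**
Reactants: 31 all-E (4S,5S,6S,5'S,6'S)-4',4'-(ethylenedioxy)-5,6,5',6'-tetrahydro-β,β-caroten-4-ol
Product: 32 all-E (4S,5S,6S,5'S,6'S)-4-hydroxy-5,6,5',6'-tetrahydro-β,β-caroten-4'-one (CNP0107241.1)
Conditions: aqueous HCl (0.5 M), THF, rt, dark, Ar; NaHCO3 quench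
Reagents that add atoms: water, O
Why: Mild acid hydrolysis of the dioxolane releases the 4'-ketone, the non-allylic 4-hydroxyl and the non-conjugated ring centres are unaffected, and the trans 5'-methyl is the thermodynamic α-epimer.

**Compound list**
1 | isobutyraldehyde (2-methylpropanal) | CC(C)C=O | starting material
2 | ethyl vinyl ketone (pent-1-en-3-one) | CCC(=O)C=C | starting material
3 | 2,2-dimethyl-5-oxoheptanal (formed in the flask) | CCC(=O)CCC(C)(C)C=O | intermediate
4 | 2,4,4-trimethylcyclohex-2-en-1-one | CC1=CC(C)(C)CCC1=O | intermediate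
5 | (1S)-2,4,4-trimethylcyclohex-2-en-1-ol | CC1=CC(C)(C)CC[C@@H]1O | intermediate
6 | tributyl({[(1S)-2,4,4-trimethylcyclohex-2-en-1-yl]oxy}methyl)stannane | CC1=CC(C)(C)CC[C@@H]1OC[Sn](CCCC)(CCCC)CCCC | intermediate
7 | {[(1S)-2,4,4-trimethylcyclohex-2-en-1-yl]oxy}methyllithium (formed in the flask) | CC1=CC(C)(C)CC[C@@H]1OC[Li] | intermediate
8 | [(1R)-2,6,6-trimethylcyclohex-2-en-1-yl]methanol | OC[C@H]1C(C)=CCCC1(C)C | intermediate
9 | benzyl [(1R)-2,6,6-trimethylcyclohex-2-en-1-yl]methyl ether | c1ccccc1COC[C@H]1C(C)=CCCC1(C)C | intermediate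
10 | {(1R,2S,3S)-3-[(benzyloxy)methyl]-2,4,4-trimethylcyclohexyl}borane (formed in the flask, drawn as the monoalkylborane) | c1ccccc1COC[C@H]1[C@@H](C)[C@H](B)CCC1(C)C | intermediate
11 | (1R,2R,3S)-3-[(benzyloxy)methyl]-2,4,4-trimethylcyclohexan-1-ol | c1ccccc1COC[C@H]1[C@@H](C)[C@H](O)CCC1(C)C | intermediate
12 | (2R,3S)-3-[(benzyloxy)methyl]-2,4,4-trimethylcyclohexan-1-one | c1ccccc1COC[C@H]1[C@@H](C)C(=O)CCC1(C)C | intermediate
13 | (2S,3S)-3-[(benzyloxy)methyl]-2,4,4-trimethylcyclohexan-1-one | c1ccccc1COC[C@H]1[C@H](C)C(=O)CCC1(C)C | intermediate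
14 | (6S,7S)-7-[(benzyloxy)methyl]-6,8,8-trimethyl-1,4-dioxaspiro[4.5]decane | c1ccccc1COC[C@H]1[C@H](C)C2(OCCO2)CCC1(C)C | intermediate
15 | [(6S,7S)-6,8,8-trimethyl-1,4-dioxaspiro[4.5]decan-7-yl]methanol | OC[C@H]1[C@H](C)C2(OCCO2)CCC1(C)C | intermediate
16 | (6S,7S)-6,8,8-trimethyl-1,4-dioxaspiro[4.5]decane-7-carbaldehyde | O=C[C@H]1[C@H](C)C2(OCCO2)CCC1(C)C | intermediate
17 | ethyl (2E)-4-(diethoxyphosphoryl)-3-methylbut-2-enoate | CCOC(=O)/C=C(\C)CP(=O)(OCC)OCC | starting material
18 | lithium salt of the α-carbanion of 17 (formed in the flask) | [Li+].CCOC(=O)/C=C(\C)[CH-]P(=O)(OCC)OCC | intermediate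
19 | ethyl (2E,4E)-3-methyl-5-[(6S,7S)-6,8,8-trimethyl-1,4-dioxaspiro[4.5]decan-7-yl]penta-2,4-dienoate | CCOC(=O)/C=C(C)/C=C/[C@H]1[C@H](C)C2(OCCO2)CCC1(C)C | intermediate
20 | (2E,4E)-3-methyl-5-[(6S,7S)-6,8,8-trimethyl-1,4-dioxaspiro[4.5]decan-7-yl]penta-2,4-dien-1-ol | OC/C=C(C)/C=C/[C@H]1[C@H](C)C2(OCCO2)CCC1(C)C | intermediate
21 | (6S,7S)-7-[(1E,3E)-5-bromo-3-methylpenta-1,3-dien-1-yl]-6,8,8-trimethyl-1,4-dioxaspiro[4.5]decane | BrC/C=C(C)/C=C/[C@H]1[C@H](C)C2(OCCO2)CCC1(C)C | intermediate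
22 | triphenyl{(2E,4E)-3-methyl-5-[(6S,7S)-6,8,8-trimethyl-1,4-dioxaspiro[4.5]decan-7-yl]penta-2,4-dien-1-yl}phosphonium bromide | [Br-].C(/C=C(C)/C=C/[C@H]1[C@H](C)C2(OCCO2)CCC1(C)C)[P+](c1ccccc1)(c1ccccc1)c1ccccc1 | intermediate
23 | ethyl (2E,4E)-3-methyl-5-[(1S,6S)-2,2,6-trimethyl-5-oxocyclohexyl]penta-2,4-dienoate | CCOC(=O)/C=C(C)/C=C/[C@H]1[C@H](C)C(=O)CCC1(C)C | intermediate
24 | ethyl (2E,4E)-5-[(1S,5S,6S)-5-hydroxy-2,2,6-trimethylcyclohexyl]-3-methylpenta-2,4-dienoate | CCOC(=O)/C=C(C)/C=C/[C@H]1[C@H](C)[C@@H](O)CCC1(C)C | intermediate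
25 | (1S,2S,3S)-3-[(1E,3E)-5-hydroxy-3-methylpenta-1,3-dien-1-yl]-2,4,4-trimethylcyclohexan-1-ol | OC/C=C(C)/C=C/[C@H]1[C@H](C)[C@@H](O)CCC1(C)C | intermediate
26 | {(2E,4E)-5-[(1S,5S,6S)-5-hydroxy-2,2,6-trimethylcyclohexyl]-3-methylpenta-2,4-dien-1-yl}triphenylphosphonium bromide | [Br-].C(/C=C(C)/C=C/[C@H]1[C@H](C)[C@@H](O)CCC1(C)C)[P+](c1ccccc1)(c1ccccc1)c1ccccc1 | intermediate
27 | (2E,4E,6E)-2,7-dimethylocta-2,4,6-trienedial | O=C/C(C)=C/C=C/C=C(C)/C=O | starting material
28 | ylide of 22 (formed in the flask) | C(/C=C(C)/C=C/[C@H]1[C@H](C)C2(OCCO2)CCC1(C)C)=P(c1ccccc1)(c1ccccc1)c1ccccc1 | intermediate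
29 | (2E,4E,6E,8E,10E,12E)-2,7,11-trimethyl-13-[(6S,7S)-6,8,8-trimethyl-1,4-dioxaspiro[4.5]decan-7-yl]trideca-2,4,6,8,10,12-hexaenal | O=C/C(C)=C/C=C/C=C(C)/C=C/C=C(C)/C=C/[C@H]1[C@H](C)C2(OCCO2)CCC1(C)C | intermediate
30 | ylide of 26 (formed in the flask) | C(/C=C(C)/C=C/[C@H]1[C@H](C)[C@@H](O)CCC1(C)C)=P(c1ccccc1)(c1ccccc1)c1ccccc1 | intermediate
31 | all-E (4S,5S,6S,5'S,6'S)-4',4'-(ethylenedioxy)-5,6,5',6'-tetrahydro-β,β-caroten-4-ol | CC(/C=C/C=C(C)/C=C/[C@H]1[C@H](C)[C@@H](O)CCC1(C)C)=C\C=C\C=C(C)\C=C\C=C(C)\C=C\[C@H]1[C@H](C)C2(OCCO2)CCC1(C)C | intermediate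
32 | all-E (4S,5S,6S,5'S,6'S)-4-hydroxy-5,6,5',6'-tetrahydro-β,β-caroten-4'-one | CC(/C=C/C=C(C)/C=C/[C@H]1[C@H](C)[C@@H](O)CCC1(C)C)=C\C=C\C=C(C)\C=C\C=C(C)\C=C\[C@H]1[C@H](C)C(=O)CCC1(C)C | target

**Step count**
Total: 22 steps. Longest linear sequence: 18 steps (1–12, 16–19, 21, 22; the branch 1–15, 20–22 is equally long).

**Three steps most likely to fail, each with a fallback**

Step 4. The [2,3] shift must form a bond next to the quaternary carbon, and a [1,2] shift or simple destannylation may compete. The fallback sets out from 5 and comes back at 8, replacing the anionic [2,3] shift by a thermal [3,3] shift with the same suprafacial chirality transfer. Johnson–Claisen rearrangement of 5 (MeC(OEt)3, cat. EtCO2H, 140 °C) gives ethyl 2-[(1R)-2,6,6-trimethylcyclohex-2-en-1-yl]acetate F1. Enolate hydroxylation (LiN(i-Pr)2, THF, −78 °C, then 3-phenyl-2-(phenylsulfonyl)oxaziridine) gives ethyl 2-hydroxy-2-[(1R)-2,6,6-trimethylcyclohex-2-en-1-yl]acetate F2 as a carbinol epimer mixture. LiAlH4 in Et2O gives 1-[(1R)-2,6,6-trimethylcyclohex-2-en-1-yl]ethane-1,2-diol F3. Glycol cleavage with NaIO4 in THF/H2O gives (1R)-2,6,6-trimethylcyclohex-2-ene-1-carbaldehyde F4, which is not isolated because it isomerises easily into conjugation, but is reduced in the same flask with NaBH4 to 8.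

Step 8. The trans preference at C5 may be modest, because the cis epimer can place its CH2OBn group axial next to the carbonyl. The fallback sets out from 12 and comes back at 13, replacing the thermodynamic sorting by an enzymatic one. The C5-epimeric ketone mixture is reduced with a ketoreductase in phosphate buffer at pH 8–8.5 (NADP+, i-PrOH), where only the 2S ketone is accepted while the remaining epimer keeps equilibrating (dynamic reductive kinetic resolution), giving (1S,2S,3S)-3-[(benzyloxy)methyl]-2,4,4-trimethylcyclohexan-1-ol F5 as a single isomer. Oxidation of F5 with Dess–Martin periodinane buffered with pyridine, which does not epimerise, returns stereopure 13. This is then ketalised in step 9 under aprotic conditions (1,2-bis(trimethylsilyloxy)ethane, cat. Me3SiOTf, −78 °C).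

Step 22. Hydrolysis of a hindered dioxolane on the acid- and oxygen-sensitive C40 polyene may be slow or may degrade the chain. The fallback sets out from 22 and comes back at 32, moving the deprotection before the polyene exists. Brief treatment of 22 with aqueous HBr in MeOH gives triphenyl{(2E,4E)-3-methyl-5-[(1S,6S)-2,2,6-trimethyl-5-oxocyclohexyl]penta-2,4-dien-1-yl}phosphonium bromide F6. Under the epoxide conditions of step 20 its ylide F7 condenses with excess 27 to give (2E,4E,6E,8E,10E,12E)-2,7,11-trimethyl-13-[(1S,6S)-2,2,6-trimethyl-5-oxocyclohexyl]trideca-2,4,6,8,10,12-hexaenal F8. Wittig reaction of F8 with 26 (through ylide 30) as in step 21 gives 32 directly. The hindered ring ketone is far less electrophilic than the polyene aldehyde, so it should not compete.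

**Further compounds**
F1 | step 4 | ethyl 2-[(1R)-2,6,6-trimethylcyclohex-2-en-1-yl]acetate | CCOC(=O)C[C@H]1C(C)=CCCC1(C)C
F2 | step 4 | ethyl 2-hydroxy-2-[(1R)-2,6,6-trimethylcyclohex-2-en-1-yl]acetate | CCOC(=O)C(O)[C@H]1C(C)=CCCC1(C)C
F3 | step 4 | 1-[(1R)-2,6,6-trimethylcyclohex-2-en-1-yl]ethane-1,2-diol | OCC(O)[C@H]1C(C)=CCCC1(C)C
F4 | step 4 | (1R)-2,6,6-trimethylcyclohex-2-ene-1-carbaldehyde | O=C[C@H]1C(C)=CCCC1(C)C
F5 | step 8 | (1S,2S,3S)-3-[(benzyloxy)methyl]-2,4,4-trimethylcyclohexan-1-ol | c1ccccc1COC[C@H]1[C@H](C)[C@@H](O)CCC1(C)C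
F6 | step 22 | triphenyl{(2E,4E)-3-methyl-5-[(1S,6S)-2,2,6-trimethyl-5-oxocyclohexyl]penta-2,4-dien-1-yl}phosphonium bromide | [Br-].C(/C=C(C)/C=C/[C@H]1[C@H](C)C(=O)CCC1(C)C)[P+](c1ccccc1)(c1ccccc1)c1ccccc1
F7 | step 22 | ylide of F6 | C(/C=C(C)/C=C/[C@H]1[C@H](C)C(=O)CCC1(C)C)=P(c1ccccc1)(c1ccccc1)c1ccccc1
F8 | step 22 | (2E,4E,6E,8E,10E,12E)-2,7,11-trimethyl-13-[(1S,6S)-2,2,6-trimethyl-5-oxocyclohexyl]trideca-2,4,6,8,10,12-hexaenal | O=C/C(C)=C/C=C/C=C(C)/C=C/C=C(C)/C=C/[C@H]1[C@H](C)C(=O)CCC1(C)C
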